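## Structural features

The target 22 is a daucane-type sesquiterpene ester. A cyclopentene (ring B: C1, C2, C3, C3a, C8a, azulene numbering) is fused through the C3a–C8a bond to a cycloheptene (ring A: C3a, C4, C5, C6, C7, C8, C8a). The hydroxymethyl group on C6 is esterified by vanillic acid. Ring B holds the tetrasubstituted alkene C3=C3a with isopropyl on C3; ring A holds the trisubstituted alkene C6=C7; the two alkenes are not conjugated. The only stereocentre is the quaternary, methyl-bearing C8a (R), flanked by C1H2, C8H2 and the sp2 carbon C3a, so no neighbouring stereocentre remains in the final structure to control it. Fragile groups are the primary allylic benzoate (ionisable by acid or zerovalent palladium), the free phenol, and the electron-rich tetrasubstituted alkene, whose protonation gives a C3a cation next to the quaternary carbon. The real difficulty is to make an all-carbon quaternary centre in a seven-membered ring as one enantiomer and still end with both alkenes in defined positions. The key step uses the following reading of ring A: with C7 as a ketone and the ring-B alkene moved to C3a=C4, the chain C7(=O)–C8H2–C8a–C3a=C4 is a γ,δ-unsaturated ketone. C8 is then the CH2 of an enol ether, C8a the far alkene carbon of a cyclopentenyl carbinol whose carbinol carbon is C4, and C5–C6 tie the two ends into a five-membered oxacycle.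

## Logic of the disconnections

22 ⇒ 21. The phenolic O–H is replaced by an O–acetyl bond. A free phenoxide would compete with the carboxylate in the ester-forming step. The demand is a final deacylation that leaves the allylic benzoate untouched.

21 ⇒ 18 + 20. The ester O–CH2 bond at C6 is cut with allylic transposition, so the electrophile carries its leaving group on C7 and an exocyclic alkene on C6. The primary ester with the C6=C7 alkene is the thermodynamic outlet of the allyl system, and the cut returns oxygen to C7, where the key step needs it. The forward step must attack at the CH2 terminus and use the carboxylate, not the aryl oxygen, as nucleophile.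

20 ⇒ 19. The aryl O–acetyl bond is cut; this is a one-step branch.

18 ⇒ 17 ⇒ 16. Two changes at the C7–O bond (carbonate to alcohol, alcohol to ketone) reach the cross-conjugated enone. The demand is strictly 1,2 reduction of an exocyclic enone.

16 ⇒ 14 (through 15). The exocyclic C=CH2 bond at C6 is traced to a C–S bond on that CH2 with hydrogen on C6. The enone would not survive a titanium methylidene, heat and acid, and the sulfide does. The forward sequence needs oxidation at sulfur in the presence of the tetrasubstituted alkene and elimination towards C6.

14 ⇒ 13. The C3=C3a alkene is moved back to C3a=C4. This restores the γ,δ-unsaturated ketone and an sp3 isopropyl-bearing C3, which links the plan to the chiral pool. The forward step is a thermodynamic alkene migration that must not disturb C8a.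

13 ⇒ 12 (key disconnection). The C8–C8a bond is cut and the C4–O bond is formed. The fused bicycle with a quaternary stereocentre becomes two monocycles joined by one bond, and the stereochemical problem becomes a secondary carbinol centre. The forward step must be a concerted, suprafacial [3,3] shift.

12 ⇒ 11. The enol ether C=CH2 is traced to a lactone C=O. The forward step is carbonyl methylenation under non-acidic conditions.

11 ⇒ 9 + 10. The S–CH2 bond is cut, revealing a conjugate acceptor. The new centre at the α-carbon need not be controlled.

9 ⇒ 6 + 7 (through 8). The bond from the carbinol carbon to the adjacent CH2 and the ring O–C(=O) bond are cut, giving an enal and a three-carbon allyl metal precursor. The forward addition must create the (S) carbinol centre, and this is the one place where epimers have to be separated.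

6 ⇒ 4 (through 5) ⇒ 2 (through 3) ⇒ 1. The enal C=C is cut (aldol), the two carbonyl carbons are reconnected as a ring alkene (ozonolysis), and the isopropyl group is traced to an isopropenyl group. The only stereocentre comes from 1 and is never α to a carbonyl group. The forward steps need selective hydrogenation of the less substituted alkene and an aldol in which the aldehyde α-carbon is the nucleophile.

## Other disconnections considered

Alternative 1: The cut takes ring B apart at three bonds, C3a–C8a, C1–C2 and C2–C3, with C2 as an added carbonyl carbon. It leads to the open-chain 1,8-enyne A1 (isopropyl alkyne at one end, 2-methylallyl unit at the other, silyl-protected C6 hydroxymethyl on a trisubstituted alkene in between). In the forward step A1 and CO, under [Rh(CO)2Cl]2 with a chiral BINAP-type bisphosphine (monovalent rhodium), would undergo a carbonylative (2+2+1) cyclisation of the Pauson–Khand type. Oxidative coupling of alkyne and alkene makes C3a–C8a and closes ring A; CO insertion and reductive elimination close ring B and give the cyclopentenone A2.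
- In favour: both rings and the quaternary centre come in one catalytic step from an achiral chain. The C3=C3a alkene appears in its final position and C6 already carries its oxygenated carbon with C6=C7 in place, so neither an alkene migration nor an allylic transposition is needed; on both points the alternative is better than the chosen plan. Either enantiomer is open by choice of ligand, whereas the chosen plan depends on the scarcer (S) enantiomer of 1; this is also a point for the alternative.
- Against: seven-ring closure in this reaction class is much less general than five- or six-ring closure and would rest here on the cis alkene in the tether. Enantioselective variants are established mainly for 1,6-enynes, so induction at a quaternary centre of a 1,8-enyne is an open question. The skipped diene of A1 can isomerise under rhodium hydrides, A1 needs a geometrically defined trisubstituted alkene, and the C2 carbonyl of A2 must be removed without moving the tetrasubstituted alkene.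
- Comparison: structurally A2 is closer to 22 than 13 is. Mechanistically the chosen plan transfers chirality stereospecifically from a purified carbinol, which is more predictable than ligand-controlled face selection in an unusual ring size. In step count the two are about equal once the synthesis of A1 and the deoxygenation are counted.

Alternative 2: The cut severs C5–C6 and C8–C8a of ring A. The three carbons C6, C7, C8 come from the diazo ester A3 and the four carbons C5, C4, C3a, C8a from the cross-conjugated dienone A4. In the forward step a chiral dirhodium tetracarboxylate such as Rh2(S-DOSP)4 would form the vinylcarbenoid from A3, cyclopropanate the vinyl group of A4 and, after Cope rearrangement in the same operation, give the bicyclic dienone ester A5.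
- In favour: two small achiral pieces are joined convergently, with enantiocontrol from a catalyst class that is strong in this tandem. C6 arrives with its carbon substituent and the C6=C7 alkene in place, so no allylic transposition is needed (better than the chosen plan). The C3 ketone is a handle for the isopropyl group. The overall count is lower (better on step economy).
- Against: in the boat-like Cope transition state the ring methyl of A4 sits on the inside, towards the cyclopropane CH2, which slows this rearrangement. The chosen plan carries the same inside methyl in its boat, so the two are equal on this point. A3 is a thermally labile diazo compound that cyclises to a pyrazole, and A4 is a polymerisable dienone. After A5 the isopropyl group must be added to a hindered conjugated ketone beside an unsaturated ester, and the oxygen then removed with transposition so that the alkene ends at C3=C3a and C4 becomes CH2. The chosen plan meets this regiochemical problem only as a single alkene migration.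
- Comparison: structurally A5 lacks the isopropyl group that the chosen plan carries from the start. Mechanistically both plans make C8–C8a by a [3,3] shift through a boat, one relaying chirality from a catalyst-made cyclopropane and the other from a separable carbinol. On step economy the alternative is the better.

Alternative 3: The cut severs C4–C5 and C8–C8a. It divides 22 into ring B with C4 attached (the allylic alcohol A6, available by reduction of 6 and activated as its trifluoroacetate A7) and the diene C5–C6–C7–C8 that already carries the aroyloxymethyl group (A8). In the forward step ionisation of A7 with ZnCl2 (or of A6 in a strongly hydrogen-bonding solvent) would give an allyl cation spread over C4, C3a and C8a. The more nucleophilic diene terminus C5 bonds to the primary end C4. The resulting tertiary allyl cation is then attacked at C8 by the ring alkene through C8a, anti to the isopropyl group, closing ring A. The C3a cation loses the C3 proton to give A9, which is identical with 21.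
- In favour: this is the shortest route by a wide margin (A6 is four steps from 1, A9 one step from 22), so it is clearly better on step economy and convergence. The final proton loss sets the C3=C3a alkene and erases the isopropyl centre in the same event, so no separate alkene migration is needed (better). The ester is in place before ring construction, so no allylic substitution endgame is needed (better).
- Against: (4+3) unions of allyl cations without a heteroatom donor and open-chain dienes have a narrow scope. The process is stepwise, and each cationic intermediate can lose a proton, be captured by trifluoroacetate or add to a second diene. A8 holds an ionisable allylic ester and the product an acid-sensitive diene, both exposed to the Lewis acid. The configuration at C8a rests only on 1,3-induction by the isopropyl group; because that centre is destroyed in the same step, any leakage appears directly as loss of enantiomeric purity, with no diastereomer left to separate.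
- Comparison: structurally this is the most direct construction. Mechanistically the chosen plan is better on stereochemical security (stereospecific shift from a separable carbinol epimer, isopropyl group only matched) and on precedent. If the cation union proved clean, the alternative would be the better plan.

Key step: step 6

Remark on the chemistry: the configurations of 12, 13 and 22 were checked against each other and are consistent. The (5S) carbinol centre, paired with the (R) isopropyl centre that (S)-limonene delivers, leads suprafacially to (8aR). Centres that are removed later (C3 of 11 and 12, C6 of 13 to 15, sulfur of 15, C7 of 17 and 18) are drawn as the expected major epimer or left open, because every such epimer converges on 22. Chromatographic separation of 9 from its C5 epimer is assumed to be feasible.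

## Route

Step 1
Reactants: 1 (S)-limonene [(4S)-1-methyl-4-(prop-1-en-2-yl)cyclohex-1-ene]
Product: 2 (S)-p-menth-1-ene [(4S)-1-methyl-4-(propan-2-yl)cyclohex-1-ene]
Conditions: H2 (1 atm, stopped after 1.0 equiv), PtO2 (0.5 mol%), EtOH, 20 °C
Reagents that add atoms: none
Why: Catalytic hydrogenation discriminates by substitution, so the 1,1-disubstituted isopropenyl alkene should be saturated well before the trisubstituted ring alkene; platinum causes little double-bond migration, so the C4 stereocentre is not touched.

Step 2
Reactants: 2 (S)-p-menth-1-ene
Product: 4 (3S)-6-oxo-3-(propan-2-yl)heptanal, via ozonide 3 (not isolated)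
Conditions: O3, CH2Cl2, −78 °C; then Me2S, −78 → 20 °C
Reagents that add atoms: ozone, [O-][O+]=O
Why: Ozonolysis with reductive work-up cleaves the only remaining alkene to a methyl ketone and an aldehyde; the stereocentre is β to the aldehyde and not enolisable.

Step 3
Reactants: 4 (3S)-6-oxo-3-(propan-2-yl)heptanal
Product: 6 (5R)-2-methyl-5-(propan-2-yl)cyclopent-1-ene-1-carbaldehyde, via aldol adduct 5 (not isolated)
Conditions: piperidine (0.3 equiv), AcOH (0.3 equiv), toluene, 80 °C, water removed
Reagents that add atoms: none
Why: Intramolecular aldol condensation under amine–acid catalysis: the enamine of the aldehyde attacks the methyl ketone (five-ring closure) and dehydration gives the tetrasubstituted enal; enamine activation makes the aldehyde α-carbon the nucleophile, which avoids the isomeric acetylcyclopentene expected under hydroxide, and the isopropyl-bearing centre is never α to a carbonyl group.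

Step 4
Reactants: 6 (5R)-2-methyl-5-(propan-2-yl)cyclopent-1-ene-1-carbaldehyde; 7 ethyl 2-(bromomethyl)prop-2-enoate
Product: 9 (5S)-3-methylidene-5-[(5R)-2-methyl-5-(propan-2-yl)cyclopent-1-en-1-yl]oxolan-2-one, via zinc alkoxide of hydroxy ester 8 (not isolated)
Conditions: Zn dust (activated), THF, 50 °C; aq NH4Cl; chromatography to remove the C5 epimer
Reagents that add atoms: none
Why: Zinc inserts into the allylic C–Br bond of 7, the allylzinc adds 1,2 to the aldehyde and the zinc alkoxide closes onto the ethyl ester without acid (Barbier-type Dreiding–Schmidt lactone synthesis); the carbinol centre is substrate-controlled, attack on the s-trans enal anti to the isopropyl group leading to the (5S) epimer, which is taken on after separation from the (5R) epimer.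

Step 5
Reactants: 9 (5S)-3-methylidene-5-[(5R)-2-methyl-5-(propan-2-yl)cyclopent-1-en-1-yl]oxolan-2-one; 10 benzenethiol
Product: 11 (3S,5S)-5-[(5R)-2-methyl-5-(propan-2-yl)cyclopent-1-en-1-yl]-3-[(phenylsulfanyl)methyl]oxolan-2-one
Conditions: Et3N (0.1 equiv), CH2Cl2, 0 → 20 °C
Reagents that add atoms: none
Why: Thia-Michael addition to the α-methylidene lactone masks the acceptor for the next steps; protonation of the lactone enolate anti to the C5 substituent should favour the cis (3S) isomer, and the C3 epimer is harmless because this centre is removed in step 8.

Step 6
Reactants: 11 (3S,5S)-5-[(5R)-2-methyl-5-(propan-2-yl)cyclopent-1-en-1-yl]-3-[(phenylsulfanyl)methyl]oxolan-2-one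
Product: 13 (3R,6S,8aR)-8a-methyl-6-[(phenylsulfanyl)methyl]-3-(propan-2-yl)-2,3,5,6,8,8a-hexahydroazulen-7(1H)-one, via 2-methylidene oxolane 12 (not isolated)
Conditions: Cp2TiMe2 (2.2 equiv), toluene, 70 °C, dark; NaHCO3, MeOH, H2O, 40 °C, filtration and drying of the toluene solution; then 2,6-di-tert-butyl-4-methylpyridine (0.1 equiv), toluene, 150 °C, sealed tube
Reagents that add atoms: dimethyltitanocene Cp2TiMe2, C[Ti](C)(C1C=CC=C1)C1C=CC=C1
Why: Cp2TiMe2 loses methane near 70 °C to give Cp2Ti=CH2, which turns the lactone carbonyl of 11 into the exocyclic enol ether of 12 through an oxatitanacyclobutane (Petasis methylenation). In 12 the atoms CH2=C2–O1–C5–C1′=C2′ form an allyl vinyl ether, and on heating a concerted [3,3] sigmatropic shift (Claisen ring expansion of a 2-methylidene-5-alkenyloxolane, a known entry to cyclohept-4-enones) joins the enol CH2 to C2′ while the C5–O1 bond breaks. The seven-membered ring is closed not by a cyclisation but by this enlargement of the oxolane by two atoms: C3 and C4 of the oxolane tie the two ends together, so the six-centre array is a boat and the new ring alkene (C3a=C4 of 13) is necessarily cis. Because only the rotamer with the oxolane C4 syn to C2′ can reach that boat and the shift is suprafacial on the allyl unit, the C8–C8a bond forms on the cyclopentene face from which oxygen departs, so the (5S) carbinol centre dictates the (8aR) quaternary centre. The isopropyl group on C5′ lies on the opposite face and does not oppose bond formation (matched case). The step needs the pericyclic path to outrun ionisation of the allylic C5–O bond, migration of the enol ether double bond into the ring and methylenation of the ketone product; destroying the titanium residues before heating, a non-polar solvent and a hindered pyridine base are meant to secure this. The ring methyl on C2′ is held on the inside of the boat against C4H2, which raises the barrier and is the reason for planning about 150 °C. Both C3 epimers of 12 should rearrange and converge later.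

Step 7
Reactants: 13 (3R,6S,8aR)-8a-methyl-6-[(phenylsulfanyl)methyl]-3-(propan-2-yl)-2,3,5,6,8,8a-hexahydroazulen-7(1H)-one
Product: 14 (6S,8aR)-8a-methyl-6-[(phenylsulfanyl)methyl]-3-(propan-2-yl)-2,4,5,6,8,8a-hexahydroazulen-7(1H)-one
Conditions: p-TsOH·H2O (0.1 equiv), toluene, 60 °C
Reagents that add atoms: none
Why: Acid-catalysed alkene isomerisation under thermodynamic control: protonation at C4 gives the tertiary C3a cation, which loses the C3 proton to form the tetrasubstituted C3=C3a alkene (the Zaitsev outcome typical of ring-fusion cations of this skeleton); the C3 stereocentre is erased by design, C8a is not involved, and epimerisation at C6 is of no consequence.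

Step 8
Reactants: 14 (6S,8aR)-8a-methyl-6-[(phenylsulfanyl)methyl]-3-(propan-2-yl)-2,4,5,6,8,8a-hexahydroazulen-7(1H)-one
Product: 16 (8aR)-8a-methyl-6-methylidene-3-(propan-2-yl)-2,4,5,6,8,8a-hexahydroazulen-7(1H)-one, via sulfoxide 15 (not isolated)
Conditions: NaIO4 (1.1 equiv), MeOH/H2O, 0 → 20 °C; extraction; then CaCO3, toluene, 100 °C
Reagents that add atoms: none
Why: Periodate oxidises the sulfide to the sulfoxide without touching the tetrasubstituted alkene, and the β-keto sulfoxide then undergoes thermal syn-elimination (sulfoxide pyrolysis) using its only β-hydrogen, the one on C6, to give the exocyclic enone; the oxygen added to sulfur leaves with the sulfenic acid.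

Step 9
Reactants: 16 (8aR)-8a-methyl-6-methylidene-3-(propan-2-yl)-2,4,5,6,8,8a-hexahydroazulen-7(1H)-one
Product: 17 (8aR)-8a-methyl-6-methylidene-3-(propan-2-yl)-1,2,4,5,6,7,8,8a-octahydroazulen-7-ol (C7 epimers)
Conditions: NaBH4, CeCl3·7H2O, MeOH, −78 → 0 °C
Reagents that add atoms: none
Why: Luche reduction: the cerium salt activates the carbonyl and the methoxyborohydrides deliver hydride 1,2, so conjugate reduction of the exocyclic enone is suppressed; the new C7 centre is removed in step 12 and its configuration does not matter.

Step 10
Reactants: 17 (8aR)-8a-methyl-6-methylidene-3-(propan-2-yl)-1,2,4,5,6,7,8,8a-octahydroazulen-7-ol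
Product: 18 methyl (8aR)-8a-methyl-6-methylidene-3-(propan-2-yl)-1,2,4,5,6,7,8,8a-octahydroazulen-7-yl carbonate
Conditions: ClCO2Me, pyridine, DMAP (cat.), CH2Cl2, 0 °C
Reagents that add atoms: methyl chloroformate, COC(=O)Cl
Why: Acylation of the secondary allylic alcohol under nucleophilic catalysis installs a leaving group that ionises irreversibly with zerovalent palladium and supplies its own base.

Step 11
Reactants: 19 vanillic acid (4-hydroxy-3-methoxybenzoic acid)
Product: 20 4-(acetyloxy)-3-methoxybenzoic acid
Conditions: Ac2O (1.5 equiv), pyridine, 20 °C; then H2O
Reagents that add atoms: acetic anhydride, CC(=O)OC(C)=O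
Why: Acetylation of the phenol; any mixed carboxylic anhydride is hydrolysed during the aqueous work-up, leaving the free acid.

Step 12
Reactants: 18 methyl (8aR)-8a-methyl-6-methylidene-3-(propan-2-yl)-1,2,4,5,6,7,8,8a-octahydroazulen-7-yl carbonate; 20 4-(acetyloxy)-3-methoxybenzoic acid
Product: 21 [(8aR)-8a-methyl-3-(propan-2-yl)-1,2,4,5,8,8a-hexahydroazulen-6-yl]methyl 4-(acetyloxy)-3-methoxybenzoate
Conditions: Pd(PPh3)4 (5 mol%), 20 (1.5 equiv), THF, 20 → 50 °C
Reagents that add atoms: none
Why: Tsuji–Trost allylic substitution: zerovalent palladium ionises the carbonate with loss of CO2 and methoxide, which deprotonates 20, and the carboxylate attacks the unhindered CH2 terminus of the allyl complex; any branched ester can re-ionise, so the primary ester with the trisubstituted C6=C7 alkene should accumulate, and both C7 epimers of 18 converge.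

Step 13
Reactants: 21 [(8aR)-8a-methyl-3-(propan-2-yl)-1,2,4,5,8,8a-hexahydroazulen-6-yl]methyl 4-(acetyloxy)-3-methoxybenzoate
Product: 22 [(8aR)-8a-methyl-3-(propan-2-yl)-1,2,4,5,8,8a-hexahydroazulen-6-yl]methyl 4-hydroxy-3-methoxybenzoate
Conditions: pyrrolidine (3 equiv), CH2Cl2, 0 °C
Reagents that add atoms: none
Why: Aminolysis of the aryl acetate: the phenoxide is a far better leaving group than the allylic alkoxide and the benzoate carbonyl is deactivated by its para oxygen, so the allylic ester should survive.

## Compound list

1 | (S)-limonene, (4S)-1-methyl-4-(prop-1-en-2-yl)cyclohex-1-ene | CC1=CC[C@H](CC1)C(C)=C | starting material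
2 | (S)-p-menth-1-ene, (4S)-1-methyl-4-(propan-2-yl)cyclohex-1-ene | CC1=CC[C@H](CC1)C(C)C | intermediate
3 | ozonide of 2, (4S)-1-methyl-4-(propan-2-yl)-7,8,9-trioxabicyclo[4.2.1]nonane (bridgehead isomers) | CC12OOC(C[C@H](CC1)C(C)C)O2 | intermediate (not isolated)
4 | (3S)-6-oxo-3-(propan-2-yl)heptanal | O=CC[C@H](CCC(C)=O)C(C)C | intermediate
5 | aldol adduct, (5R)-2-hydroxy-2-methyl-5-(propan-2-yl)cyclopentane-1-carbaldehyde (C1 and C2 open) | O=CC1C(C)(O)CC[C@@H]1C(C)C | intermediate (not isolated)
6 | (5R)-2-methyl-5-(propan-2-yl)cyclopent-1-ene-1-carbaldehyde | O=CC1=C(C)CC[C@@H]1C(C)C | intermediate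
7 | ethyl 2-(bromomethyl)prop-2-enoate | C=C(CBr)C(=O)OCC | starting material
8 | ethyl (4S)-4-hydroxy-2-methylidene-4-[(5R)-2-methyl-5-(propan-2-yl)cyclopent-1-en-1-yl]butanoate (formed as its bromozinc alkoxide) | CCOC(=O)C(=C)C[C@H](O)C1=C(C)CC[C@@H]1C(C)C | intermediate (not isolated)
9 | (5S)-3-methylidene-5-[(5R)-2-methyl-5-(propan-2-yl)cyclopent-1-en-1-yl]oxolan-2-one | O=C1O[C@H](C2=C(C)CC[C@@H]2C(C)C)CC1=C | intermediate
10 | benzenethiol (thiophenol) | Sc1ccccc1 | starting material
11 | (3S,5S)-5-[(5R)-2-methyl-5-(propan-2-yl)cyclopent-1-en-1-yl]-3-[(phenylsulfanyl)methyl]oxolan-2-one | O=C1O[C@H](C2=C(C)CC[C@@H]2C(C)C)C[C@@H]1CSc3ccccc3 | intermediate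
12 | (3S,5S)-2-methylidene-5-[(5R)-2-methyl-5-(propan-2-yl)cyclopent-1-en-1-yl]-3-[(phenylsulfanyl)methyl]oxolane | C=C1O[C@H](C2=C(C)CC[C@@H]2C(C)C)C[C@@H]1CSc3ccccc3 | intermediate (not isolated)
13 | (3R,6S,8aR)-8a-methyl-6-[(phenylsulfanyl)methyl]-3-(propan-2-yl)-2,3,5,6,8,8a-hexahydroazulen-7(1H)-one | O=C1C[C@@]2(C)CC[C@H](C(C)C)C2=CC[C@@H]1CSc3ccccc3 | intermediate
14 | (6S,8aR)-8a-methyl-6-[(phenylsulfanyl)methyl]-3-(propan-2-yl)-2,4,5,6,8,8a-hexahydroazulen-7(1H)-one | O=C1C[C@@]2(C)CCC(C(C)C)=C2CC[C@@H]1CSc3ccccc3 | intermediate
15 | (6S,8aR)-6-[(benzenesulfinyl)methyl]-8a-methyl-3-(propan-2-yl)-2,4,5,6,8,8a-hexahydroazulen-7(1H)-one (both configurations at sulfur) | O=C1C[C@@]2(C)CCC(C(C)C)=C2CC[C@@H]1CS(=O)c3ccccc3 | intermediate (not isolated)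
16 | (8aR)-8a-methyl-6-methylidene-3-(propan-2-yl)-2,4,5,6,8,8a-hexahydroazulen-7(1H)-one | O=C1C[C@@]2(C)CCC(C(C)C)=C2CCC1=C | intermediate
17 | (8aR)-8a-methyl-6-methylidene-3-(propan-2-yl)-1,2,4,5,6,7,8,8a-octahydroazulen-7-ol (C7 epimers) | OC1C[C@@]2(C)CCC(C(C)C)=C2CCC1=C | intermediate
18 | methyl (8aR)-8a-methyl-6-methylidene-3-(propan-2-yl)-1,2,4,5,6,7,8,8a-octahydroazulen-7-yl carbonate (C7 epimers) | COC(=O)OC1C[C@@]2(C)CCC(C(C)C)=C2CCC1=C | intermediate
19 | vanillic acid, 4-hydroxy-3-methoxybenzoic acid | COc1cc(C(=O)O)ccc1O | starting material
20 | 4-(acetyloxy)-3-methoxybenzoic acid | COc1cc(C(=O)O)ccc1OC(C)=O | intermediate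
21 | [(8aR)-8a-methyl-3-(propan-2-yl)-1,2,4,5,8,8a-hexahydroazulen-6-yl]methyl 4-(acetyloxy)-3-methoxybenzoate | COc1cc(C(=O)OCC2=CC[C@@]3(C)CCC(C(C)C)=C3CC2)ccc1OC(C)=O | intermediate
22 | [(8aR)-8a-methyl-3-(propan-2-yl)-1,2,4,5,8,8a-hexahydroazulen-6-yl]methyl 4-hydroxy-3-methoxybenzoate | COc1cc(C(=O)OCC2=CC[C@@]3(C)CCC(C(C)C)=C3CC2)ccc1O | target

## Step count and least certain steps

Total step count: 13. Longest linear sequence: 12 steps (from 1 to 22 through steps 1 to 10, 12 and 13); step 11 is a one-step side branch from 19.

Step 6 (key step). The most likely failure is a slow sigmatropic shift, because the ring methyl is held inside the boat against the oxolane CH2. Three processes could then take over: heterolysis of the allylic C–O bond (with [1,3] recombination or erosion of chirality transfer), migration of the enol ether double bond into the ring under residual titanium Lewis acids, and methylenation of the newly formed ketone by surviving titanium methylidene. Fallback: starting from 11, methylenation with Cp2Ti(μ-Cl)(μ-CH2)AlMe2 in THF/pyridine at −40 → 0 °C would give 12, isolated quickly on basic alumina. Treatment with iBu3Al in CH2Cl2 at −78 → 20 °C should promote the Claisen ring expansion at low temperature and reduce the aluminium-bound ketone in the same flask by β-hydride transfer, giving the cycloheptenol F1. Swern oxidation (DMSO, (COCl)2, Et3N), which tolerates the sulfide, returns to 13. The fidelity of chirality transfer would have to be checked, because the Lewis acid increases the ionic character of the shift.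

Step 4. The most likely failure is poor facial selectivity in the addition to the enal together with incomplete separation of the carbinol epimers. Because the isopropyl centre is erased in step 7, any (5R) epimer carried forward ends as the enantiomer of 22. Fallback: starting from 6, the Barbier reaction run with Zn in THF/saturated aq NH4Cl at 20 °C should stop at the open hydroxy ester, obtained as 8 mixed with its carbinol epimer, ethyl (4R)-4-hydroxy-2-methylidene-4-[(5R)-2-methyl-5-(propan-2-yl)cyclopent-1-en-1-yl]butanoate F2. Oxidation of the mixture (Dess–Martin periodinane, NaHCO3, CH2Cl2) gives the ketone F3. Reduction with (R)-Me-CBS oxazaborolidine and catecholborane at −78 °C, with the cyclopentenyl group as the large substituent, should return 8 alone under reagent control. NaH (cat.) in THF closes the lactone and the route is rejoined at 9.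

Step 7. The most likely failure is diversion of the C3a cation: a 1,2-methyl shift from C8a (loss of the stereocentre), scattering of the alkene towards the isopropylidene position, or acid-induced loss of thiophenol. Fallback: starting from 13, a radical hydrogen-atom-transfer isomerisation with a chloro cobalt salen complex Co(salen)Cl (trivalent cobalt) and catalytic PhSiH3 in benzene at 20 °C would move the alkene through a tertiary C3a radical, with no carbocation. It rejoins the route at 14 and makes no new compound (F0).

Step 12. The most likely failures are attack at the ring terminus or by methoxide, acetyl transfer that frees a phenoxide which then O-allylates, or β-hydride loss from the allyl complex to a triene. Fallback: starting from 17, SOCl2 in Et2O at 0 °C should give, by chlorination with allylic transposition, the primary allylic chloride F4. Alkylation of 19 with F4 and KHCO3 in DMF, in which only the carboxylic acid is deprotonated, would give 22 directly. This rejoins the route at 22 and makes steps 10, 11 and 13 unnecessary.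

## Further compounds

F1 | step 6 | (3R,6S,8aR)-8a-methyl-6-[(phenylsulfanyl)methyl]-3-(propan-2-yl)-1,2,3,5,6,7,8,8a-octahydroazulen-7-ol (C7 epimers) | OC1C[C@@]2(C)CC[C@H](C(C)C)C2=CC[C@@H]1CSc3ccccc3
F2 | step 4 | ethyl (4R)-4-hydroxy-2-methylidene-4-[(5R)-2-methyl-5-(propan-2-yl)cyclopent-1-en-1-yl]butanoate | CCOC(=O)C(=C)C[C@@H](O)C1=C(C)CC[C@@H]1C(C)C
F3 | step 4 | ethyl 2-methylidene-4-[(5R)-2-methyl-5-(propan-2-yl)cyclopent-1-en-1-yl]-4-oxobutanoate | CCOC(=O)C(=C)CC(=O)C1=C(C)CC[C@@H]1C(C)C
F0 | step 7 | none | none
F4 | step 12 | (8aR)-6-(chloromethyl)-8a-methyl-3-(propan-2-yl)-1,2,4,5,8,8a-hexahydroazulene | ClCC1=CC[C@@]2(C)CCC(C(C)C)=C2CC1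
A1 | alternative 1 | tert-butyl(dimethyl){[(2E)-5-methyl-2-(5-methylhex-3-yn-1-yl)hexa-2,5-dien-1-yl]oxy}silane | C=C(C)C/C=C(\CCC#CC(C)C)CO[Si](C)(C)C(C)(C)C
A2 | alternative 1 | (8aS)-6-({[tert-butyl(dimethyl)silyl]oxy}methyl)-8a-methyl-3-(propan-2-yl)-4,5,8,8a-tetrahydroazulen-2(1H)-one | CC(C)(C)[Si](C)(C)OCC1=CC[C@@]2(C)CC(=O)C(C(C)C)=C2CC1
A3 | alternative 2 | methyl 2-diazobut-3-enoate | COC(=O)C(=[N+]=[N-])C=C
A4 | alternative 2 | 2-ethenyl-3-methylcyclopent-2-en-1-one | CC1=C(C=C)C(=O)CC1
A5 | alternative 2 | methyl (8aR)-8a-methyl-3-oxo-1,2,3,5,8,8a-hexahydroazulene-6-carboxylate | COC(=O)C1=CC[C@@]2(C)CCC(=O)C2=CC1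
A6 | alternative 3 | [(5R)-2-methyl-5-(propan-2-yl)cyclopent-1-en-1-yl]methanol | OCC1=C(C)CC[C@@H]1C(C)C
A7 | alternative 3 | [(5R)-2-methyl-5-(propan-2-yl)cyclopent-1-en-1-yl]methyl trifluoroacetate | O=C(OCC1=C(C)CC[C@@H]1C(C)C)C(F)(F)F
A8 | alternative 3 | 2-methylidenebut-3-en-1-yl 4-(acetyloxy)-3-methoxybenzoate | C=CC(=C)COC(=O)c1ccc(OC(C)=O)c(OC)c1
A9 | alternative 3 | [(8aR)-8a-methyl-3-(propan-2-yl)-1,2,4,5,8,8a-hexahydroazulen-6-yl]methyl 4-(acetyloxy)-3-methoxybenzoate (identical with 21) | COc1cc(C(=O)OCC2=CC[C@@]3(C)CCC(C(C)C)=C3CC2)ccc1OC(C)=O
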